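**Retrosynthetic overview**
- Sauriol A ⇒ ester cleavage and twofold Dakin oxidation of a C2-symmetric bis(5-alkyl-o-vanillin pivalate); each catechol is carried as a salicylaldehyde until the end.
- Both aryl–CH2 bonds ⇒ one blue-light nickel/iridium twofold deoxygenative arylation of (2S,3S)-2,3-dimethylbutane-1,4-diol with two molecules of 5-bromo-o-vanillin pivalate; the stereocentres sit β to the reacting carbons.
- The C2 diol ⇒ LiAlH4 opening of trans-3,4-dimethyl-γ-butyrolactone ⇒ trans-selective enolate methylation of (S)-4-methyl-γ-butyrolactone ⇒ regioselective oxidative lactonization of purchased (S)-2-methylbutane-1,4-diol. The purchased centre directs the second one.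
- Rings: both arenes are purchased; the only ring made is the temporary lactone (step 1), opened again in step 3.

Assumption: the target SMILES is read as the (2R,3R) enantiomer, and the (S)-methylbutanediol and 5-bromo-o-vanillin are taken as inexpensive catalogue compounds.

**Route**

Step 1
Reactants: 1 (S)-2-methylbutane-1,4-diol
Product: 3 (S)-4-methyldihydrofuran-2(3H)-one, via lactol 2 (not isolated)
Conditions: Cu(MeCN)4OTf (5 mol %), 2,2'-bipyridine (5 mol %), TEMPO (5 mol %), N-methylimidazole (10 mol %), air, MeCN, rt
Reagents that add atoms: none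
Why: Copper/nitroxyl aerobic alcohol oxidation–lactonization oxidises the unbranched C4 hydroxyl faster than the β-branched C1 hydroxyl (expected roughly 5–10:1), the aldehyde-level product is present as lactol 2 and is oxidised on, so the carbonyl ends remote from the methyl group and the purchased stereocentre is untouched; the minor α-methyl regioisomer is removed by chromatography.

Step 2
Reactants: 3 (S)-4-methyldihydrofuran-2(3H)-one
Product: 5 (3S,4S)-3,4-dimethyldihydrofuran-2(3H)-one, via lithium enolate 4 (not isolated)
Conditions: LDA (1.05 equiv, commercial solution), THF, −78 °C; MeI (1.5 equiv), −78 to −45 °C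
Reagents that add atoms: iodomethane, CI
Why: Kinetic lactone enolate alkylation, in which LDA removes an α-proton (the β-stereocentre is not acidic) and iodomethane enters the enolate face opposite the adjacent C4 methyl, setting C3 as S (trans, expected at least 10:1) under control of the purchased stereocentre.

Step 3
Reactants: 5 (3S,4S)-3,4-dimethyldihydrofuran-2(3H)-one
Product: 6 (2S,3S)-2,3-dimethylbutane-1,4-diol
Conditions: LiAlH4 (1.5 equiv), THF, 0 °C to rt; then H2O/aq NaOH work-up
Reagents that add atoms: none
Why: Hydride reduction of a lactone to the 1,4-diol, with no new stereocentre and no epimerisation because the aldehyde-level intermediate is reduced faster than it enolises, giving the C2-symmetric diol with both descriptors unchanged.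

Step 4
Reactants: 7 5-bromo-2-hydroxy-3-methoxybenzaldehyde
Product: 8 4-bromo-2-formyl-6-methoxyphenyl 2,2-dimethylpropanoate
Conditions: PivCl (1.3 equiv), Et3N (1.5 equiv), DMAP (5 mol %), CH2Cl2, 0 °C to rt
Reagents that add atoms: pivaloyl chloride, CC(C)(C)C(Cl)=O
Why: DMAP-catalysed O-acylation of the phenol, which masks the acidic, nickel-chelating salicylaldehyde hydroxyl for the cross-coupling and is cleaved later under the Dakin conditions.

Step 5
Reactants: 6 (2S,3S)-2,3-dimethylbutane-1,4-diol; 8 4-bromo-2-formyl-6-methoxyphenyl 2,2-dimethylpropanoate (two molecules of 8 are built into the product, one at each terminus of 6)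
Product: 10 4,4'-[(2R,3R)-2,3-dimethylbutane-1,4-diyl]bis(2-formyl-6-methoxyphenyl) bis(2,2-dimethylpropanoate), via bis-benzoxazoline diether 9 (not isolated)
Conditions: (a) 6 (1.0 equiv), 5,7-di-tert-butyl-3-phenylbenzoxazolium tetrafluoroborate (2.1 equiv), pyridine (2.1 equiv), MTBE, rt, 20 min, filter; (b) 8 (3.0 equiv), Ir(ppy)2(dtbbpy)PF6 (2 mol %), NiBr2(dtbbpy) (10 mol %), quinuclidine (3.5 equiv), phthalimide (0.5 equiv), DMA/MTBE, 450 nm LEDs, rt
Reagents that add atoms: 4-bromo-2-formyl-6-methoxyphenyl pivalate (second equivalent of 8), COc1cc(Br)cc(C=O)c1OC(=O)C(C)(C)C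
Why: Proposed new method: a one-pot twofold deoxygenative C(sp3)–C(sp2) arylation of a free 1,4-diol that joins two molecules of 8 to the two termini of 6, in which both primary hydroxyls are first condensed with the benzoxazolium salt to bis-aminal 9, the excited iridium photocatalyst oxidises each aminal nitrogen, quinuclidine removes the adjacent C–H and β-scission of the resulting carbon radical expels the benzoxazolone and a primary alkyl radical that is captured by the aryl–nickel bromide formed from 8 and zerovalent nickel, reductive elimination from trivalent nickel then forging each Ar–CH2 bond, the closest known reaction type being the nickel/photoredox deoxygenative arylation of single NHC-activated alcohols with aryl bromides; both stereocentres lie β to the radical carbon and are carried through unchanged (S,S becomes R,R only through CIP priorities).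

Step 6
Reactants: 10 4,4'-[(2R,3R)-2,3-dimethylbutane-1,4-diyl]bis(2-formyl-6-methoxyphenyl) bis(2,2-dimethylpropanoate)
Product: 13 Sauriol A [5,5'-[(2R,3R)-2,3-dimethylbutane-1,4-diyl]bis(3-methoxybenzene-1,2-diol)], via free bis-salicylaldehyde 11 (not isolated), via bis-formate 12 (not isolated)
Conditions: 2 M NaOH (10 equiv), THF/H2O, Ar, rt, 1 h; then 30% H2O2 (2.4 equiv), 0 °C to rt; then 1 M HCl to pH 2 (degassed solvents throughout)
Reagents that add atoms: hydrogen peroxide, OO
Why: Ester saponification followed by Dakin oxidation, in which hydroxide cleaves the aryl pivalates (helped by the neighbouring formyl hydrate), hydroperoxide adds to each o-hydroxybenzaldehyde and the electron-rich aryl group migrates to oxygen (Baeyer–Villiger type) to give formates 12 that hydrolyse in situ to the catechols; no stereocentre is involved.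

**Compound list**

1 | (S)-2-methylbutane-1,4-diol | C[C@H](CO)CCO | starting material
2 | (4S)-4-methyloxolan-2-ol (lactol, anomer mixture) | C[C@@H]1COC(O)C1 | intermediate
3 | (S)-4-methyldihydrofuran-2(3H)-one | C[C@@H]1COC(=O)C1 | intermediate
4 | lithium (S)-4-methyl-4,5-dihydrofuran-2-olate | C[C@@H]1COC(O[Li])=C1 | intermediate
5 | (3S,4S)-3,4-dimethyldihydrofuran-2(3H)-one (trans) | C[C@@H]1COC(=O)[C@H]1C | intermediate
6 | (2S,3S)-2,3-dimethylbutane-1,4-diol | OC[C@@H](C)[C@H](C)CO | intermediate
7 | 5-bromo-2-hydroxy-3-methoxybenzaldehyde | COc1cc(Br)cc(C=O)c1O | starting material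
8 | 4-bromo-2-formyl-6-methoxyphenyl 2,2-dimethylpropanoate | COc1cc(Br)cc(C=O)c1OC(=O)C(C)(C)C | intermediate
9 | (2S,3S)-1,4-bis[(5,7-di-tert-butyl-3-phenyl-2,3-dihydro-1,3-benzoxazol-2-yl)oxy]-2,3-dimethylbutane (aminal carbons unassigned) | CC(C)(C)c1cc(C(C)(C)C)c2OC(OC[C@@H](C)[C@H](C)COC3Oc4c(C(C)(C)C)cc(C(C)(C)C)cc4N3c3ccccc3)N(c3ccccc3)c2c1 | intermediate
10 | 4,4'-[(2R,3R)-2,3-dimethylbutane-1,4-diyl]bis(2-formyl-6-methoxyphenyl) bis(2,2-dimethylpropanoate) | COc1cc(C[C@@H](C)[C@H](C)Cc2cc(OC)c(OC(=O)C(C)(C)C)c(C=O)c2)cc(C=O)c1OC(=O)C(C)(C)C | intermediate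
11 | 5,5'-[(2R,3R)-2,3-dimethylbutane-1,4-diyl]bis(2-hydroxy-3-methoxybenzaldehyde) (present as its disodium phenoxide) | COc1cc(C[C@@H](C)[C@H](C)Cc2cc(OC)c(O)c(C=O)c2)cc(C=O)c1O | intermediate
12 | 5,5'-[(2R,3R)-2,3-dimethylbutane-1,4-diyl]bis(2-hydroxy-3-methoxyphenyl) diformate | COc1cc(C[C@@H](C)[C@H](C)Cc2cc(OC)c(O)c(OC=O)c2)cc(OC=O)c1O | intermediate
13 | Sauriol A, 5,5'-[(2R,3R)-2,3-dimethylbutane-1,4-diyl]bis(3-methoxybenzene-1,2-diol) | COc1cc(C[C@@H](C)[C@H](C)Cc2cc(O)c(O)c(OC)c2)cc(O)c1O | target

**Step count and risks**

Total steps: 6. Longest linear sequence: 5 (steps 1, 2, 3, 5, 6).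

Most likely to fail, step 5 (the proposed new step). The risks are these:
- The second arylation may lag behind the first.
- The primary radical formed at one terminus can abstract the weak aminal hydrogen of the other terminus (1,6-hydrogen shift), which would end that terminus as a methyl group.
- The aryl aldehyde is an extra burden on the radical conditions. Ir(ppy)2(dtbbpy)PF6 is chosen because its excited state is not oxidising enough to turn quinuclidine into a hydrogen-abstracting radical cation, so the formyl C–H should be left alone.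

The fallback uses known chemistry and sets out from 6. Iodination with I2, PPh3 and imidazole in CH2Cl2 gives (2S,3S)-1,4-diiodo-2,3-dimethylbutane F1. Zinc insertion (Zn dust, LiCl, THF, 40 °C) gives [(2S,3S)-2,3-dimethylbutane-1,4-diyl]bis(iodozinc) F2, used in solution. A twofold Negishi coupling with 8 (2.4 equiv), Pd(OAc)2 (4 mol %) and SPhos (8 mol %) in THF at rt then comes back to the route at 10. Alkylzinc iodides tolerate the aldehyde and the pivalate, and the stereocentres are again β to the metal-bearing carbon.

Second, step 6. The bis-catechol is electron-rich and can be over-oxidised in alkaline peroxide, and the two hindered pivalates must cleave before the peroxide is added. The fallback unveils the catechol before the coupling and sets out from 7 (with 6 as partner). Dakin oxidation of 7 (NaOH, H2O2, then HCl) passes through 5-bromo-2-hydroxy-3-methoxyphenyl formate F3 and gives 5-bromo-3-methoxybenzene-1,2-diol F4. Benzylation (BnBr, K2CO3, DMF) gives 1,2-bis(benzyloxy)-5-bromo-3-methoxybenzene F5. Coupling of F5 with 6 through 9 under the step 5 conditions gives 5,5'-[(2R,3R)-2,3-dimethylbutane-1,4-diyl]bis[1,2-bis(benzyloxy)-3-methoxybenzene] F6. Hydrogenolysis (H2, 10% Pd/C, EtOAc/MeOH) comes back to the route at 13.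

Third, step 2. Iodomethane is a small electrophile, so the trans:cis ratio may be modest. The cis lactone is hard to separate and would end as the meso diastereomer. The fallback sets out from 3. Enolate 4 (LDA, THF, −78 °C) is alkylated with chloromethyl phenyl sulfide (DMPU, −78 to −20 °C) to give (3S,4S)-4-methyl-3-[(phenylsulfanyl)methyl]oxolan-2-one F7. The larger electrophile should raise the trans selectivity, and the UV-active diastereomers separate on silica. Desulfurisation with Raney Ni in EtOH at rt comes back to the route at 5.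

Further compounds
F1 | step 5 | (2S,3S)-1,4-diiodo-2,3-dimethylbutane | IC[C@@H](C)[C@H](C)CI
F2 | step 5 | [(2S,3S)-2,3-dimethylbutane-1,4-diyl]bis(iodozinc) | I[Zn]C[C@@H](C)[C@H](C)C[Zn]I
F3 | step 6 | 5-bromo-2-hydroxy-3-methoxyphenyl formate | COc1cc(Br)cc(OC=O)c1O
F4 | step 6 | 5-bromo-3-methoxybenzene-1,2-diol | COc1cc(Br)cc(O)c1O
F5 | step 6 | 1,2-bis(benzyloxy)-5-bromo-3-methoxybenzene | COc1cc(Br)cc(OCc2ccccc2)c1OCc1ccccc1
F6 | step 6 | 5,5'-[(2R,3R)-2,3-dimethylbutane-1,4-diyl]bis[1,2-bis(benzyloxy)-3-methoxybenzene] | COc1cc(C[C@@H](C)[C@H](C)Cc2cc(OC)c(OCc3ccccc3)c(OCc3ccccc3)c2)cc(OCc2ccccc2)c1OCc1ccccc1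
F7 | step 2 | (3S,4S)-4-methyl-3-[(phenylsulfanyl)methyl]oxolan-2-one | C[C@@H]1COC(=O)[C@H]1CSc1ccccc1
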